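The numbers in the tables were generated by integration on assumed constants.

The left-handed product of the red flask has stood near 65.9 % since about 6.00 h, with 14.9 % of left-handed substrate still beside it, and we must choose what to do at 25 h.

| flask | left-handed substrate | right-handed substrate | coupling partner | free catalyst | racemization catalyst | remark | time |
|---|---|---|---|---|---|---|---|
| red | 0.050 M | 0.050 M | 0.20 M | 0.90 mM | 0.50 mM | the very flask that is asked about, followed so far |  |
| ochre | 0.050 M | 0.050 M | 0.30 M | 0.90 mM | 0.50 mM | run made earlier |  |
| flask | 0.050 M | 0.050 M | 0.200 M | 0.90 mM | 0.50 mM |  | 25 h |

red run (percent of the left-handed substrate and right-handed substrate together charged)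

| time / h | left-handed product / % | left-handed substrate / % |
|---|---|---|
| 2.00 | 58.0 | 6.6 |
| 4.00 | 62.6 | 9.6 |
| 6.00 | 65.2 | 13.1 |
| 8.00 | 64.9 | 13.7 |
| 10.0 | 65.4 | 14.8 |
| 12.0 | 65.6 | 15.1 |
| 15.0 | 65.9 | 14.9 |

ochre run (percent of the left-handed substrate and right-handed substrate together charged)

| time / min | left-handed product / % | left-handed substrate / % |
|---|---|---|
| 15.0 | 42.6 | 9.1 |
| 30.0 | 50.3 | 3.8 |
| 50.0 | 54.1 | 2.9 |
| 60.0 | 55.7 | 3.0 |
| 80.0 | 57.4 | 3.0 |
| 90.0 | 58.7 | 3.1 |
| 120 | 60.9 | 4.1 |

(readings scatter by 0.3 percentage points)

- free catalyst is single-handed; left-handed substrate and right-handed substrate are mirror images of each other, charged as a racemate, each of them at the stated concentration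
- left-handed product that was removed still counts
- "the catalyst" is free catalyst with its forms; racemization catalyst is a second catalyst
- additions bring no volume worth counting

- delta: change nothing and wait 25 h more
- eta: at 25 h add coupling partner, 50.0 % of the amount charged, then wait 25 h
- alpha: at 25 h add free catalyst, 100 % of the amount charged, then wait 25 h
- theta: at 25 h take out 90 % of the left-handed product then present, then wait 25 h

- left-handed product, in percent of the left-handed substrate and right-handed substrate together first charged, at 25 h
- which option adds most left-handed product ("none" when 2 percentage points or less is all one gets) (delta / eta / alpha / theta / none)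
- left-handed product present, with what was taken out counted in, in percent of the left-handed substrate and right-handed substrate together first charged, after delta
- left-handed product present, with what was taken out counted in, in percent of the left-handed substrate and right-handed substrate together first charged, after alpha

Turn the choice round: what would have to be true for fresh catalyst to be the right move? By the last red reading, left-handed product has taken 32.9 % of the coupling partner charge. So alpha needs the remainder still in the flask and the catalyst dead, while eta needs the reverse.

Both pictures share one measurable thing, the pseudo-first-order coefficient k, which is the rate of left-handed product per left-handed substrate. In the ochre run, k reads 4.78 h⁻¹ across the first two readings and 1.22 h⁻¹ across the last two; if we take the fall between these two readings as exponential, its decay rate reads 0.991 h⁻¹. Integrating that exponential over unlimited time gives its start value divided by its decay rate. We call this the reach, the number of e-foldings of left-handed substrate that a charge can deliver. Scaled to the red partner charge, the reach is 4.66.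

We commit to a size for the case that partner is what went: a renewal of 50.0 % of the charge carries 2.33 e-foldings, and we reckon a gain of 13 percentage points, above the 2 points margin.

The forecast says 66 % now, 66.3 % after delta, and alpha as best with 82 %: “So the catalyst dies”.

The flask gives 65.5 %; eta is best, adding 15 points against our 13 points, and alpha stays at 65.5 %.

    coupling partner + free catalyst + left-handed substrate → free catalyst + left-handed product (k = 580 L² mol⁻² min⁻¹)
    coupling partner + free catalyst + right-handed substrate → free catalyst + right-handed product (k = 10.0 L² mol⁻² min⁻¹)
    left-handed substrate + racemization catalyst ⇌ right-handed substrate + racemization catalyst, rate k3*[racemization catalyst]*[left-handed substrate] forward; the back reaction follows from the equilibrium constant (k = 7.60 L mol⁻¹ min⁻¹)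
    coupling partner → decomposed reagent (k = 0.00890 min⁻¹)
    2 free catalyst ⇌ resting dimer (K = 3100 L mol⁻¹, k = 5.30 L mol⁻¹ min⁻¹)

The run without decomposition of coupling partner reaches 91.6 % of left-handed product at 25 h instead of 65.5 %, so that step is the main reason for the shortfall. At 25.0 h the coupling partner stands at 0 % of its charge, while free catalyst and resting dimer hold 34.3 % and 65.7 % of the catalyst. The neighbour flask with a quarter of the partner charge has a reach of 1.16, which reckons 34.4 % of left-handed product, and that flask gave 29.9 %.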